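**Retrosynthetic overview**
1. The target is a 7-methyljuglone whose C2 carries C8' of a 7'-methylchromone-5'-carboxylic acid (chromone atoms primed). The acid, the C5 hydroxyl and the quinone are unmasked last, from a methyl ester, a methyl ether and a 4-methoxy-1-naphthol.
2. Feature used: in quinone ring B (C1, C2, C3, C4, C4a, C8a) the unit C3(H)=C2(C8') is bracketed by carbonyl carbons C4 (on C4a, peri to the C5 oxygen) and C1 (on C8a). This is the imprint of a terminal arylacetylene inserted between a carbene carbon and a CO.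
3. Key disconnection: a Dötz [3+2+1] benzannulation of the methoxy(2-methoxy-4-methylphenyl)carbene pentacarbonylchromium complex with the 8'-ethynylchromone ester cuts C4–C3, C2–C1 and C1–C8a. The crowded C2–C8' bond arrives ready-made as the aryl–alkyne bond.
4. Ethynylchromone: 3,5-dimethoxytoluene takes its acetyl between the two oxygens by lithiation, because Friedel–Crafts acylation of orcinol goes para to OH. Iodine is set on the acetophenone ortho to the OH that becomes O1', because a 5'-hydroxychromone is expected to iodinate at C6'. Pyranone closure, Sonogashira coupling and OMe → OH → OTf → CO2Me follow.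
5. Ring order: the chromone benzene ring and ring A are bought, the pyranone ring is closed in step 4, and quinone ring B is closed last, in step 11.

Key step: step 11

Assumption: the target SMILES holds no stereodescriptor and the molecule has no stereocentre. The hindered C2–C8' axis is left unspecified, and the material is made as the racemate if rotation is slow.

**Step 1**
Reactants: 1 3,5-dimethoxytoluene
Product: 3 1-(2,6-dimethoxy-4-methylphenyl)ethan-1-one, via aryllithium 2 (not isolated)
Conditions: n-BuLi, THF, 0 °C to rt; MeC(O)N(OMe)Me, −78 °C to rt; 1 M HCl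
Reagents that add atoms: N-methoxy-N-methylacetamide, CC(=O)N(C)OC
Why: Directed ortho-metalation removes the proton between the two methoxy groups (doubly coordinated and most acidic), and acylation with the Weinreb amide stops at the ketone, which places the acetyl where electrophilic acylation would not.

**Step 2**
Reactants: 3 1-(2,6-dimethoxy-4-methylphenyl)ethan-1-one
Product: 4 1-(2-hydroxy-6-methoxy-4-methylphenyl)ethan-1-one
Conditions: BCl3 (1.1 equiv), CH2Cl2, −78 to 0 °C; H2O
Reagents that add atoms: none
Why: In this chelation-controlled Lewis-acid ether cleavage, BCl3 bound to the ketone oxygen cleaves one ortho O–CH3 bond, the six-membered boron chelate then protects the second, and the two methoxy groups are equivalent, so only one product can form.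

**Step 3**
Reactants: 4 1-(2-hydroxy-6-methoxy-4-methylphenyl)ethan-1-one
Product: 5 1-(2-hydroxy-3-iodo-6-methoxy-4-methylphenyl)ethan-1-one
Conditions: NIS (1.05 equiv), CF3CO2H (cat.), MeCN, 0 °C to rt, dark
Reagents that add atoms: N-iodosuccinimide, O=C1CCC(=O)N1I
Why: Electrophilic aromatic iodination should take C3, which is ortho to the hydrogen-bonded OH, para to OMe and next to the small OH, rather than C5, which is wedged between CH3 and an in-plane OCH3 (the bias that sends halogen to C3 of 2-hydroxy-4,6-dimethoxyacetophenone), so the iodine sits beside the oxygen that becomes O1', on the future C8'.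

**Step 4**
Reactants: 5 1-(2-hydroxy-3-iodo-6-methoxy-4-methylphenyl)ethan-1-one
Product: 7 8-iodo-5-methoxy-7-methyl-4H-chromen-4-one, via enaminone 6 (not isolated)
Conditions: Me2NCH(OMe)2, toluene, 100 °C; evaporate; conc. HCl, CH2Cl2, 40 °C
Reagents that add atoms: N,N-dimethylformamide dimethyl acetal, COC(OC)N(C)C
Why: In this enaminone route to 2,3-unsubstituted chromones, the acetyl CH3 condenses with the amide acetal, and acid then lets the phenol add to the β-carbon and expel dimethylamine, which closes the pyranone ring by addition–elimination.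

**Step 5**
Reactants: 7 8-iodo-5-methoxy-7-methyl-4H-chromen-4-one
Product: 8 5-hydroxy-8-iodo-7-methyl-4H-chromen-4-one
Conditions: BCl3 (2 equiv), CH2Cl2, −78 °C to rt; H2O
Reagents that add atoms: none
Why: Chelation-assisted ether cleavage of a methoxy group peri to the C4' carbonyl is standard for 5-methoxychromones and flavones, and it is done before the alkyne is present because boron halides add to alkynes.

**Step 6**
Reactants: 8 5-hydroxy-8-iodo-7-methyl-4H-chromen-4-one; 9 triisopropylsilylacetylene
Product: 10 5-hydroxy-7-methyl-8-[(triisopropylsilyl)ethynyl]-4H-chromen-4-one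
Conditions: PdCl2(PPh3)2 (5 mol %), CuI (10 mol %), Et3N, DMF, 60 °C, Ar
Reagents that add atoms: none
Why: This is a Sonogashira coupling of an aryl iodide in which a tertiary amine avoids amine attack at C2' of the pyranone, the chelated C5' hydroxyl is a spectator, and the bulky silyl group is chosen because a trimethylsilyl alkyne would be at risk in the warm MeOH–Et3N of step 8.

**Step 7**
Reactants: 10 5-hydroxy-7-methyl-8-[(triisopropylsilyl)ethynyl]-4H-chromen-4-one
Product: 11 7-methyl-4-oxo-8-[(triisopropylsilyl)ethynyl]-4H-chromen-5-yl trifluoromethanesulfonate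
Conditions: Tf2O, pyridine, CH2Cl2, 0 °C
Reagents that add atoms: trifluoromethanesulfonic anhydride, O=S(=O)(OS(=O)(=O)C(F)(F)F)C(F)(F)F
Why: O-sulfonylation of a phenol with triflic anhydride is strong enough to overcome the hydrogen bond to the C4' carbonyl, and nothing else in 10 is nucleophilic.

**Step 8**
Reactants: 11 7-methyl-4-oxo-8-[(triisopropylsilyl)ethynyl]-4H-chromen-5-yl trifluoromethanesulfonate
Product: 12 methyl 7-methyl-4-oxo-8-[(triisopropylsilyl)ethynyl]-4H-chromene-5-carboxylate
Conditions: Pd(OAc)2 (10 mol %), dppp, CO (1 atm), Et3N, MeOH–DMF, 65 °C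
Reagents that add atoms: carbon monoxide, [C-]#[O+]; methanol, CO
Why: In this palladium-catalysed alkoxycarbonylation of an aryl triflate, zerovalent palladium adds readily to the electron-poor C5'–O bond, CO inserts, methanol captures the acylpalladium species, and the capped alkyne cannot take part.

**Step 9**
Reactants: 12 methyl 7-methyl-4-oxo-8-[(triisopropylsilyl)ethynyl]-4H-chromene-5-carboxylate
Product: 13 methyl 8-ethynyl-7-methyl-4-oxo-4H-chromene-5-carboxylate
Conditions: Bu4NF, AcOH, THF, 0 °C to rt
Reagents that add atoms: none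
Why: Fluoride-induced protodesilylation of an alkynylsilane is fast on this electron-poor arylalkyne, and the acetic acid buffer keeps basic species away from C2' of the pyranone and from the ester.

**Step 10**
Reactants: 14 1-bromo-2-methoxy-4-methylbenzene; 15 chromium hexacarbonyl Cr(CO)6
Product: 18 pentacarbonyl[methoxy(2-methoxy-4-methylphenyl)methylidene]chromium, via aryllithium 16 (not isolated), via lithium acylchromate 17 (not isolated)
Conditions: n-BuLi, Et2O, −78 to 0 °C; Cr(CO)6, Et2O, 0 °C to rt; evaporate; Me3OBF4, CH2Cl2, 0 °C to rt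
Reagents that add atoms: trimethyloxonium tetrafluoroborate, C[O+](C)C.F[B-](F)(F)F
Why: In this Fischer carbene synthesis, bromine–lithium exchange fixes the metal at the carbon ortho to OMe, the aryllithium adds to a CO ligand, and hard O-methylation of the acylate gives the methoxycarbene complex.

**Step 11**
Reactants: 18 pentacarbonyl[methoxy(2-methoxy-4-methylphenyl)methylidene]chromium; 13 methyl 8-ethynyl-7-methyl-4-oxo-4H-chromene-5-carboxylate
Product: 20 methyl 8-(1-hydroxy-4,5-dimethoxy-7-methylnaphthalen-2-yl)-7-methyl-4-oxo-4H-chromene-5-carboxylate, via Cr(CO)3 naphthol complex 19 (not isolated)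
Conditions: 18 (1.3 equiv), degassed THF (ca. 0.1 M), 55–60 °C, Ar; then air, Et2O–CH2Cl2, rt
Reagents that add atoms: none
Why: Thermal loss of a cis CO from 18 opens a site for alkyne 13, which inserts into the Cr=C bond (C4–C3) to give a vinylcarbene, CO then migrates to the former internal alkyne carbon (C2–C1) to give a vinylketene complex, and this closes onto the free ortho carbon of the anisyl ring (C1–C8a). Ring B is therefore closed by a 6π electrocyclisation of the aryl vinylketene followed by tautomerisation to the naphthol, which air releases from complex 19. The reaction is the Dötz benzannulation of an aryl(methoxy)carbene chromium complex with a terminal arylacetylene, a known entry to 2-aryl-4-methoxy-1-naphthols that includes ortho-substituted arylacetylenes. The first selectivity needed is the chromonyl group next to the CO-derived C1, and sterics secure it, because the larger alkyne substituent avoids the carbene carbon and hydrogen against a 2,6-disubstituted aryl is the largest difference available. The second is the choice of ortho carbon, settled by the 2-methoxy group, which blocks one site so that this oxygen ends at C5, peri to C4 and remote from the aryl on C2. No stereocentre is formed, the neutral medium leaves pyranone and ester untouched, and THF is preferred to MeCN or DMF because strong donor solvents divert aryl carbenes to indenes.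

**Step 12**
Reactants: 20 methyl 8-(1-hydroxy-4,5-dimethoxy-7-methylnaphthalen-2-yl)-7-methyl-4-oxo-4H-chromene-5-carboxylate
Product: 21 methyl 8-(5-methoxy-7-methyl-1,4-dioxo-1,4-dihydronaphthalen-2-yl)-7-methyl-4-oxo-4H-chromene-5-carboxylate
Conditions: (NH4)2Ce(NO3)6 (2.5 equiv), MeCN–H2O, 0 °C
Reagents that add atoms: water, O
Why: In this oxidative demethylation of a 4-methoxy-1-naphthol, two one-electron oxidations by tetravalent cerium let water attack C4 and expel methanol, while the lone C5 methoxy group, the chromone and the ester are not oxidised at 0 °C.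

**Step 13**
Reactants: 21 methyl 8-(5-methoxy-7-methyl-1,4-dioxo-1,4-dihydronaphthalen-2-yl)-7-methyl-4-oxo-4H-chromene-5-carboxylate
Product: 22 methyl 8-(5-hydroxy-7-methyl-1,4-dioxo-1,4-dihydronaphthalen-2-yl)-7-methyl-4-oxo-4H-chromene-5-carboxylate
Conditions: BCl3 (4 equiv), CH2Cl2, −78 to 0 °C; H2O
Reagents that add atoms: none
Why: Chelation-assisted ether cleavage removes the C5 methoxy group peri to the C4 quinone carbonyl at low temperature, the excess reagent covers the other Lewis-basic carbonyls, and chloride is a poorer nucleophile toward C3 of the quinone than bromide.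

**Step 14**
Reactants: 22 methyl 8-(5-hydroxy-7-methyl-1,4-dioxo-1,4-dihydronaphthalen-2-yl)-7-methyl-4-oxo-4H-chromene-5-carboxylate
Product: 23 8-(5-hydroxy-7-methyl-1,4-dioxo-1,4-dihydronaphthalen-2-yl)-7-methyl-4-oxo-4H-chromene-5-carboxylic acid (target)
Conditions: aq. H2SO4 (3 M)–AcOH, 90 °C, N2
Reagents that add atoms: water, O
Why: Acid-catalysed acyl–oxygen ester hydrolysis with a non-nucleophilic mineral acid is chosen because chromones and juglones tolerate acid, whereas hydroxide would open the pyranone at C2' and degrade the hydroxyquinone.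

**Compound list**
1 | 3,5-dimethoxytoluene (orcinol dimethyl ether) | COc1cc(C)cc(OC)c1 | starting material
2 | (2,6-dimethoxy-4-methylphenyl)lithium | [Li]c1c(OC)cc(C)cc1OC | intermediate
3 | 1-(2,6-dimethoxy-4-methylphenyl)ethan-1-one | CC(=O)c1c(OC)cc(C)cc1OC | intermediate
4 | 1-(2-hydroxy-6-methoxy-4-methylphenyl)ethan-1-one | CC(=O)c1c(O)cc(C)cc1OC | intermediate
5 | 1-(2-hydroxy-3-iodo-6-methoxy-4-methylphenyl)ethan-1-one | CC(=O)c1c(O)c(I)c(C)cc1OC | intermediate
6 | (E)-3-(dimethylamino)-1-(2-hydroxy-3-iodo-6-methoxy-4-methylphenyl)prop-2-en-1-one | CN(C)/C=C/C(=O)c1c(O)c(I)c(C)cc1OC | intermediate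
7 | 8-iodo-5-methoxy-7-methyl-4H-chromen-4-one | COc1cc(C)c(I)c2occc(=O)c12 | intermediate
8 | 5-hydroxy-8-iodo-7-methyl-4H-chromen-4-one | Cc1cc(O)c2c(=O)ccoc2c1I | intermediate
9 | triisopropylsilylacetylene | C#C[Si](C(C)C)(C(C)C)C(C)C | starting material
10 | 5-hydroxy-7-methyl-8-[(triisopropylsilyl)ethynyl]-4H-chromen-4-one | Cc1cc(O)c2c(=O)ccoc2c1C#C[Si](C(C)C)(C(C)C)C(C)C | intermediate
11 | 7-methyl-4-oxo-8-[(triisopropylsilyl)ethynyl]-4H-chromen-5-yl trifluoromethanesulfonate | Cc1cc(OS(=O)(=O)C(F)(F)F)c2c(=O)ccoc2c1C#C[Si](C(C)C)(C(C)C)C(C)C | intermediate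
12 | methyl 7-methyl-4-oxo-8-[(triisopropylsilyl)ethynyl]-4H-chromene-5-carboxylate | COC(=O)c1cc(C)c(C#C[Si](C(C)C)(C(C)C)C(C)C)c2occc(=O)c12 | intermediate
13 | methyl 8-ethynyl-7-methyl-4-oxo-4H-chromene-5-carboxylate | C#Cc1c(C)cc(C(=O)OC)c2c(=O)ccoc12 | intermediate
14 | 1-bromo-2-methoxy-4-methylbenzene | COc1cc(C)ccc1Br | starting material
15 | chromium hexacarbonyl Cr(CO)6 | O=C=[Cr](=C=O)(=C=O)(=C=O)(=C=O)=C=O | starting material
16 | (2-methoxy-4-methylphenyl)lithium | [Li]c1ccc(C)cc1OC | intermediate
17 | lithium pentacarbonyl[(2-methoxy-4-methylphenyl)(oxido)methylidene]chromate | [Li+].[O-]C(c1ccc(C)cc1OC)=[Cr](=C=O)(=C=O)(=C=O)(=C=O)=C=O | intermediate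
18 | pentacarbonyl[methoxy(2-methoxy-4-methylphenyl)methylidene]chromium | COC(c1ccc(C)cc1OC)=[Cr](=C=O)(=C=O)(=C=O)(=C=O)=C=O | intermediate
19 | tricarbonylchromium complex of naphthol 20, Cr(CO)3 η6-bound to the new ring B (written as arene plus Cr(CO)3 fragment) | COc1cc(-c2c(C)cc(C(=O)OC)c3c(=O)ccoc23)c(O)c2cc(C)cc(OC)c12.O=C=[Cr](=C=O)=C=O | intermediate
20 | methyl 8-(1-hydroxy-4,5-dimethoxy-7-methylnaphthalen-2-yl)-7-methyl-4-oxo-4H-chromene-5-carboxylate | COc1cc(-c2c(C)cc(C(=O)OC)c3c(=O)ccoc23)c(O)c2cc(C)cc(OC)c12 | intermediate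
21 | methyl 8-(5-methoxy-7-methyl-1,4-dioxo-1,4-dihydronaphthalen-2-yl)-7-methyl-4-oxo-4H-chromene-5-carboxylate | COC(=O)c1cc(C)c(C2=CC(=O)c3c(OC)cc(C)cc3C2=O)c2occc(=O)c12 | intermediate
22 | methyl 8-(5-hydroxy-7-methyl-1,4-dioxo-1,4-dihydronaphthalen-2-yl)-7-methyl-4-oxo-4H-chromene-5-carboxylate | COC(=O)c1cc(C)c(C2=CC(=O)c3c(O)cc(C)cc3C2=O)c2occc(=O)c12 | intermediate
23 | 8-(5-hydroxy-7-methyl-1,4-dioxo-1,4-dihydronaphthalen-2-yl)-7-methyl-4-oxo-4H-chromene-5-carboxylic acid | Cc1cc(O)c2c(c1)C(=O)C(c1c(C)cc(C(=O)O)c3c(=O)ccoc13)=CC2=O | target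

**Step count**
Total step count: 14.
Longest linear sequence: 13 steps (steps 1–9, then steps 11–14). The carbene branch is step 10.

**Steps most likely to fail**

1. Step 11. Uptake of the crowded, acceptor-substituted arylacetylene by the unsaturated carbene may be slow. Thermal decay of the carbene, closure without CO insertion (indene or furan pathways) or alkyne oligomerisation could then outrun the annulation.
The fallback sets out from carbene 18 and iodide 8 and comes back to the route at quinone 21. It keeps the benzannulation for ring B but takes the bulky aryl group out of it. Carbene 18 is heated with commercial 2-ethynyl-4,4,5,5-tetramethyl-1,3,2-dioxaborolane (THF, 55 °C, then air). This is a small terminal alkyne of a class known to undergo the reaction with boron next to the new hydroxyl. It should give 4,5-dimethoxy-7-methyl-2-(4,4,5,5-tetramethyl-1,3,2-dioxaborolan-2-yl)naphthalen-1-ol F1. MeI and K2CO3 in acetone give 4,4,5,5-tetramethyl-2-(1,4,5-trimethoxy-7-methylnaphthalen-2-yl)-1,3,2-dioxaborolane F2. Suzuki–Miyaura coupling with 8 (Pd(OAc)2, SPhos, K3PO4, toluene, 90 °C) gives 5-hydroxy-7-methyl-8-(1,4,5-trimethoxy-7-methylnaphthalen-2-yl)-4H-chromen-4-one F3. Tf2O and pyridine give 7-methyl-4-oxo-8-(1,4,5-trimethoxy-7-methylnaphthalen-2-yl)-4H-chromen-5-yl trifluoromethanesulfonate F4. Methoxycarbonylation as in step 8 gives methyl 7-methyl-4-oxo-8-(1,4,5-trimethoxy-7-methylnaphthalen-2-yl)-4H-chromene-5-carboxylate F5. Finally (NH4)2Ce(NO3)6 in MeCN–H2O oxidises the 1,4-dimethoxy ring to 21.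

2. Step 3. Site selection between C3 and C5 of the phenol ether may be poor, or a second iodination may follow the first.
The fallback sets out from 4 and comes back at 7. The pyranone is closed first and the halogen is introduced afterwards under the para-directing control of an ether instead of a chelated phenol. Me2NCH(OMe)2 converts 4 into (E)-3-(dimethylamino)-1-(2-hydroxy-6-methoxy-4-methylphenyl)prop-2-en-1-one F6. HCl in CH2Cl2 closes this to 5-methoxy-7-methyl-4H-chromen-4-one F7. NIS with CF3CO2H then iodinates para to the C5' methoxy group at C8', the site preference known for 5-alkoxy flavones, to give 7.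

3. Step 14. Hydrolysis of the ester next to the peri carbonyl may be slow. Prolonged heating would then allow addition of water or acetate to C3 of the quinone and gradual breakdown of the hydroxyquinone.
The fallback sets out from triflate 11 and comes back at target 23. It replaces the methyl ester by a benzyl ester, so that no hydrolysis is needed. Carbonylation of 11 as in step 8, with benzyl alcohol in DMF in place of methanol, gives benzyl 7-methyl-4-oxo-8-[(triisopropylsilyl)ethynyl]-4H-chromene-5-carboxylate F8. Bu4NF and AcOH give benzyl 8-ethynyl-7-methyl-4-oxo-4H-chromene-5-carboxylate F9. Benzannulation with 18 as in step 11 gives benzyl 8-(1-hydroxy-4,5-dimethoxy-7-methylnaphthalen-2-yl)-7-methyl-4-oxo-4H-chromene-5-carboxylate F10. (NH4)2Ce(NO3)6 gives benzyl 8-(5-methoxy-7-methyl-1,4-dioxo-1,4-dihydronaphthalen-2-yl)-7-methyl-4-oxo-4H-chromene-5-carboxylate F11. One treatment with BCl3 (CH2Cl2, −78 to 0 °C) then cleaves the benzyl–oxygen bond of the ester and the chelated C5 methyl ether together, to give 23.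

**Further compounds**
F1 | step 11 | 4,5-dimethoxy-7-methyl-2-(4,4,5,5-tetramethyl-1,3,2-dioxaborolan-2-yl)naphthalen-1-ol | COc1cc(B2OC(C)(C)C(C)(C)O2)c(O)c2cc(C)cc(OC)c12
F2 | step 11 | 4,4,5,5-tetramethyl-2-(1,4,5-trimethoxy-7-methylnaphthalen-2-yl)-1,3,2-dioxaborolane | COc1cc(B2OC(C)(C)C(C)(C)O2)c(OC)c2cc(C)cc(OC)c12
F3 | step 11 | 5-hydroxy-7-methyl-8-(1,4,5-trimethoxy-7-methylnaphthalen-2-yl)-4H-chromen-4-one | COc1cc(-c2c(C)cc(O)c3c(=O)ccoc23)c(OC)c2cc(C)cc(OC)c12
F4 | step 11 | 7-methyl-4-oxo-8-(1,4,5-trimethoxy-7-methylnaphthalen-2-yl)-4H-chromen-5-yl trifluoromethanesulfonate | COc1cc(-c2c(C)cc(OS(=O)(=O)C(F)(F)F)c3c(=O)ccoc23)c(OC)c2cc(C)cc(OC)c12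
F5 | step 11 | methyl 7-methyl-4-oxo-8-(1,4,5-trimethoxy-7-methylnaphthalen-2-yl)-4H-chromene-5-carboxylate | COc1cc(-c2c(C)cc(C(=O)OC)c3c(=O)ccoc23)c(OC)c2cc(C)cc(OC)c12
F6 | step 3 | (E)-3-(dimethylamino)-1-(2-hydroxy-6-methoxy-4-methylphenyl)prop-2-en-1-one | CN(C)/C=C/C(=O)c1c(O)cc(C)cc1OC
F7 | step 3 | 5-methoxy-7-methyl-4H-chromen-4-one | COc1cc(C)cc2occc(=O)c12
F8 | step 14 | benzyl 7-methyl-4-oxo-8-[(triisopropylsilyl)ethynyl]-4H-chromene-5-carboxylate | O=C(OCc1ccccc1)c1cc(C)c(C#C[Si](C(C)C)(C(C)C)C(C)C)c2occc(=O)c12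
F9 | step 14 | benzyl 8-ethynyl-7-methyl-4-oxo-4H-chromene-5-carboxylate | C#Cc1c(C)cc(C(=O)OCc2ccccc2)c2c(=O)ccoc12
F10 | step 14 | benzyl 8-(1-hydroxy-4,5-dimethoxy-7-methylnaphthalen-2-yl)-7-methyl-4-oxo-4H-chromene-5-carboxylate | COc1cc(-c2c(C)cc(C(=O)OCc3ccccc3)c3c(=O)ccoc23)c(O)c2cc(C)cc(OC)c12
F11 | step 14 | benzyl 8-(5-methoxy-7-methyl-1,4-dioxo-1,4-dihydronaphthalen-2-yl)-7-methyl-4-oxo-4H-chromene-5-carboxylate | O=C(OCc1ccccc1)c1cc(C)c(C2=CC(=O)c3c(OC)cc(C)cc3C2=O)c2occc(=O)c12
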